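**Strategy**

Everything rests on making the C1–C2 bond of ring B last. C1 sits between ring A and the pendant aryl ring; with that ring carried as a para-phenol, C1 can become the exocyclic carbon of a p-quinone methide, while C2 is the α-carbon of a γ-lactone (C9, O, C9') fused at C2–C3. One treatment with base releases both partners, the lactone enolate adds to the quinone methide, ring B closes, and C1 and C2 are set from the single centre C3. The precursor is (R)-β-(3,4-dimethoxybenzyl)-γ-butyrolactone bearing, ortho to its benzylic CH2 on ring A, a (4-hydroxy-3-methoxyphenyl)(p-tolylsulfonyl)methyl group, a sulfinate leaving group that has no enolisable or acylating site.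

Key step: step 8

Remark: lignan numbering is used throughout (C1 bears the pendant aryl ring, C2 and C3 bear C9 and C9', C4 is the benzylic CH2, ring A is the dimethoxybenzo ring, ring B the carbocycle C1–C4/C4a/C8a); the target is (1R,2S,3R), that is 1,2-trans-2,3-cis; the carbinol, acetal and sulfonyl-bearing carbons of 13–18 are carried as epimer mixtures, since C1 becomes planar in 19.

**Route**

Step 1
Reactants: 1 3-(3,4-dimethoxyphenyl)propanoic acid; 2 (S)-4-benzyloxazolidin-2-one
Product: 4 (S)-4-benzyl-3-[3-(3,4-dimethoxyphenyl)propanoyl]oxazolidin-2-one, via mixed pivalic anhydride 3 (not isolated)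
Conditions: t-BuCOCl, Et3N, THF, −20 °C; then 2, LiCl, −20 °C → rt
Reagents that add atoms: none
Why: N-acylation of the oxazolidinone by a mixed pivalic anhydride under LiCl/Et3N activation is a standard way to load an Evans auxiliary, and the hindered pivaloyl carbonyl of 3 directs attack to the arylpropanoyl carbon.

Step 2
Reactants: 4 (S)-4-benzyl-3-[3-(3,4-dimethoxyphenyl)propanoyl]oxazolidin-2-one; 5 tert-butyl bromoacetate
Product: 7 tert-butyl (3R)-4-[(4S)-4-benzyl-2-oxooxazolidin-3-yl]-3-(3,4-dimethoxybenzyl)-4-oxobutanoate, via sodium Z-enolate 6 (not isolated)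
Conditions: NaN(SiMe3)2, THF, −78 °C; then 5, −78 → −40 °C
Reagents that add atoms: none
Why: Evans asymmetric alkylation, in which the chelated Z-enolate 6 is attacked by the bromoacetate on the face opposite the C4 benzyl group of the (S)-auxiliary, which sets the new centre as R, the minor diastereomer being removable by chromatography or crystallisation.

Step 3
Reactants: 7 tert-butyl (3R)-4-[(4S)-4-benzyl-2-oxooxazolidin-3-yl]-3-(3,4-dimethoxybenzyl)-4-oxobutanoate
Product: 9 (R)-4-(3,4-dimethoxybenzyl)dihydrofuran-2(3H)-one [(R)-β-(3,4-dimethoxybenzyl)-γ-butyrolactone], via hydroxy tert-butyl ester 8 (not isolated)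
Conditions: LiBH4, MeOH (1.1 equiv), THF, 0 °C; aqueous work-up; then TsOH·H2O (10 mol %), toluene, 80 °C
Reagents that add atoms: none
Why: LiBH4 reduces the imide carbonyl in preference to the tert-butyl ester and releases the auxiliary, and acid-catalysed loss of isobutene with lactonisation of 8 then gives the γ-lactone without touching the stereocentre, which is no longer α to a carbonyl group.

Step 4
Reactants: 9 (R)-4-(3,4-dimethoxybenzyl)dihydrofuran-2(3H)-one
Product: 11 4,5-dimethoxy-2-{[(3R)-5-oxotetrahydrofuran-3-yl]methyl}benzaldehyde, via aryl chloromethyl methyl ether 10 (not isolated)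
Conditions: Cl2CHOMe, SnCl4, CH2Cl2, −10 → 0 °C; then H2O
Reagents that add atoms: dichloromethyl methyl ether, ClC(Cl)OC (formyl carbon); water, O (carbonyl oxygen on hydrolysis)
Why: Rieche formylation, an electrophilic aromatic substitution that 4-alkylveratroles undergo para to the 3-methoxy group and ortho to the alkyl chain, while the lactone only binds Lewis acid and the β-stereocentre cannot enolise.

Step 5
Reactants: 12 4-bromo-2-methoxyphenol
Product: 13 2-(4-bromo-2-methoxyphenoxy)tetrahydro-2H-pyran (racemic acetal)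
Conditions: 3,4-dihydro-2H-pyran, pyridinium p-toluenesulfonate (cat.), CH2Cl2, rt
Reagents that add atoms: 3,4-dihydro-2H-pyran, C1=COCCC1
Why: Acid-catalysed addition of the phenol to the enol ether (tetrahydropyranylation) masks the acidic OH for the Grignard step with a group that is shed under the acid of step 7.

Step 6
Reactants: 13 2-(4-bromo-2-methoxyphenoxy)tetrahydro-2H-pyran; 11 4,5-dimethoxy-2-{[(3R)-5-oxotetrahydrofuran-3-yl]methyl}benzaldehyde
Product: 15 (4R)-4-{2-[hydroxy(3-methoxy-4-(tetrahydro-2H-pyran-2-yloxy)phenyl)methyl]-4,5-dimethoxybenzyl}dihydrofuran-2(3H)-one (epimers at the carbinol and acetal carbons), via aryl Grignard reagent 14 (not isolated)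
Conditions: 13, Mg, I2 (cat.), THF, 45 °C; then slow addition to 11, THF, −78 → −40 °C; aq NH4Cl
Reagents that add atoms: none
Why: Grignard addition to the aldehyde, which at −78 °C is far more electrophilic than the γ-lactone, so a slight excess of 14 should leave the lactone intact; the carbinol carbon forms without control, which does not matter because it becomes planar in step 8.

Step 7
Reactants: 15 (4R)-4-{2-[hydroxy(3-methoxy-4-(tetrahydro-2H-pyran-2-yloxy)phenyl)methyl]-4,5-dimethoxybenzyl}dihydrofuran-2(3H)-one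
Product: 17 (4R)-4-{2-[(4-hydroxy-3-methoxyphenyl)(4-methylphenylsulfonyl)methyl]-4,5-dimethoxybenzyl}dihydrofuran-2(3H)-one (both epimers at the sulfonyl-bearing carbon), via phenolic benzhydrol 16 (not isolated)
Conditions: p-TolSO2Na (4 equiv), 1 M aq HCl (4 equiv), THF, 0 °C → rt
Reagents that add atoms: sodium p-toluenesulfinate, Cc1ccc(cc1)S(=O)[O-].[Na+]
Why: Aqueous acid removes the aryl tetrahydropyranyl acetal and ionises the doubly activated benzhydrol 16 to the p-hydroxybenzhydryl cation (a protonated quinone methide), which the sulfinate captures at sulfur in an SN1 sulfonylation, the usual entry to p-hydroxybenzyl sulfones, excess sulfinate outrunning Friedel–Crafts self-condensation and the γ-lactone being stable to dilute acid.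

Step 8
Reactants: 17 (4R)-4-{2-[(4-hydroxy-3-methoxyphenyl)(4-methylphenylsulfonyl)methyl]-4,5-dimethoxybenzyl}dihydrofuran-2(3H)-one
Product: 20 (3aR,9R,9aS)-9-(4-hydroxy-3-methoxyphenyl)-6,7-dimethoxy-3a,4,9,9a-tetrahydronaphtho[2,3-c]furan-1(3H)-one (cis-fused lactone, aryl trans to C9; 1R,2S,3R in lignan numbering), via dilithium phenoxide enolate 18 (not isolated), via quinone methide lithium enolate 19 (not isolated)
Conditions: LiN(SiMe3)2 (2.3 equiv), THF (0.01 M), −78 °C, slow addition of 17 to the base; then −78 → 0 °C; aq NH4Cl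
Reagents that add atoms: none
Why: Proposed new method: two equivalents of amide give the lithium phenoxide and the lactone enolate at C2 (18), on warming the phenoxide expels p-toluenesulfinate to form the p-quinone methide 19, and C2 adds to its exocyclic carbon C1 in a 1,6-addition that restores the aromatic guaiacyl ring. The closest known reaction types are the base-mediated 1,6-addition of stabilised carbon nucleophiles to p-quinone methides released in the flask from p-hydroxybenzyl sulfones and the routine alkylation of β-benzyl-γ-butyrolactone lithium enolates; new is an unstabilised lactone enolate as tethered donor, which should work because it is a much stronger nucleophile than the stabilised donors of the known cases and meets the acceptor within the same molecule. Ring B closes in a 6-exo-trig mode with respect to the C1=C1' bond of the quinone methide (6-enolexo at the enolate). C2 is controlled by the tether, since C4–C4a–C8a lets C1 reach only the enolate face that carries the C3–C4 bond, which gives the cis-fused lactone, and any trans-fused material would be epimerised by the residual base to this more stable isomer. C1 is controlled by C3 through a half-chair transition state in which the quinoid ring stands pseudo-axial, clear of the peri hydrogen H8 of ring A, and on the face opposite C9 and C9', the other pseudo-axial placement being 1,3-syn to C9'. The step needs intramolecular C–C bond formation to beat oligomerisation of the quinone methide and self-condensation of the enolate, which slow inverse addition at high dilution and low temperature (enolate formed before sulfinate loss) and a leaving group without acidic or acylating sites are meant to secure.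

Step 9
Reactants: 20 (3aR,9R,9aS)-9-(4-hydroxy-3-methoxyphenyl)-6,7-dimethoxy-3a,4,9,9a-tetrahydronaphtho[2,3-c]furan-1(3H)-one
Product: 21 [(1R,2S,3R)-1-(4-hydroxy-3-methoxyphenyl)-6,7-dimethoxy-1,2,3,4-tetrahydronaphthalene-2,3-diyl]dimethanol
Conditions: LiAlH4 (3 equiv), THF, 0 °C → rt; then 1 M HCl
Reagents that add atoms: none
Why: LiAlH4 reduction of the lactone to the 1,4-diol is fast at 0 °C, uses one extra hydride at the phenol and breaks no bond to C1, C2 or C3, C2 being in any case the thermodynamic epimer of the lactone.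

Step 10
Reactants: 21 [(1R,2S,3R)-1-(4-hydroxy-3-methoxyphenyl)-6,7-dimethoxy-1,2,3,4-tetrahydronaphthalene-2,3-diyl]dimethanol
Product: 22 (1R,2S,3R)-1-(3,4-dimethoxyphenyl)-6,7-dimethoxy-2,3-bis(methoxymethyl)-1,2,3,4-tetrahydronaphthalene
Conditions: NaH (5 equiv), MeI (6 equiv), THF–DMF, 0 °C → rt
Reagents that add atoms: iodomethane, CI
Why: Williamson etherification, in which NaH forms the phenoxide and both primary alkoxides and MeI methylates all three in one operation, no stereocentre carrying a hydrogen acidic enough to be removed.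

**Compound list**

1 | 3-(3,4-dimethoxyphenyl)propanoic acid | COc1ccc(CCC(=O)O)cc1OC | starting material
2 | (S)-4-benzyloxazolidin-2-one | O=C1N[C@@H](Cc2ccccc2)CO1 | starting material
3 | 3-(3,4-dimethoxyphenyl)propanoic pivalic anhydride | COc1ccc(CCC(=O)OC(=O)C(C)(C)C)cc1OC | intermediate
4 | (S)-4-benzyl-3-[3-(3,4-dimethoxyphenyl)propanoyl]oxazolidin-2-one | COc1ccc(CCC(=O)N2[C@@H](Cc3ccccc3)COC2=O)cc1OC | intermediate
5 | tert-butyl bromoacetate | CC(C)(C)OC(=O)CBr | starting material
6 | sodium Z-enolate of 4 | COc1ccc(C/C=C(\[O-])N2[C@@H](Cc3ccccc3)COC2=O)cc1OC.[Na+] | intermediate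
7 | tert-butyl (3R)-4-[(4S)-4-benzyl-2-oxooxazolidin-3-yl]-3-(3,4-dimethoxybenzyl)-4-oxobutanoate | COc1ccc(C[C@H](CC(=O)OC(C)(C)C)C(=O)N2[C@@H](Cc3ccccc3)COC2=O)cc1OC | intermediate
8 | tert-butyl (R)-3-(3,4-dimethoxybenzyl)-4-hydroxybutanoate | COc1ccc(C[C@H](CC(=O)OC(C)(C)C)CO)cc1OC | intermediate
9 | (R)-4-(3,4-dimethoxybenzyl)dihydrofuran-2(3H)-one | O1C[C@H](Cc2ccc(OC)c(OC)c2)CC1=O | intermediate
10 | (4R)-4-{2-[chloro(methoxy)methyl]-4,5-dimethoxybenzyl}dihydrofuran-2(3H)-one | O1C[C@H](Cc2cc(OC)c(OC)cc2C(Cl)OC)CC1=O | intermediate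
11 | 4,5-dimethoxy-2-{[(3R)-5-oxotetrahydrofuran-3-yl]methyl}benzaldehyde | O1C[C@H](Cc2cc(OC)c(OC)cc2C=O)CC1=O | intermediate
12 | 4-bromo-2-methoxyphenol | COc1cc(Br)ccc1O | starting material
13 | 2-(4-bromo-2-methoxyphenoxy)tetrahydro-2H-pyran | COc1cc(Br)ccc1OC1CCCCO1 | intermediate
14 | [3-methoxy-4-(tetrahydro-2H-pyran-2-yloxy)phenyl]magnesium bromide | COc1cc([Mg]Br)ccc1OC1CCCCO1 | intermediate
15 | (4R)-4-{2-[hydroxy(3-methoxy-4-(tetrahydro-2H-pyran-2-yloxy)phenyl)methyl]-4,5-dimethoxybenzyl}dihydrofuran-2(3H)-one | O1C[C@H](Cc2cc(OC)c(OC)cc2C(O)c2ccc(OC3CCCCO3)c(OC)c2)CC1=O | intermediate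
16 | (4R)-4-{2-[hydroxy(4-hydroxy-3-methoxyphenyl)methyl]-4,5-dimethoxybenzyl}dihydrofuran-2(3H)-one | O1C[C@H](Cc2cc(OC)c(OC)cc2C(O)c2ccc(O)c(OC)c2)CC1=O | intermediate
17 | (4R)-4-{2-[(4-hydroxy-3-methoxyphenyl)(4-methylphenylsulfonyl)methyl]-4,5-dimethoxybenzyl}dihydrofuran-2(3H)-one | O1C[C@H](Cc2cc(OC)c(OC)cc2C(c2ccc(O)c(OC)c2)S(=O)(=O)c2ccc(C)cc2)CC1=O | intermediate
18 | dilithium salt of 17 (lithium phenoxide and lithium lactone enolate) | O1C[C@H](Cc2cc(OC)c(OC)cc2C(c2ccc([O-])c(OC)c2)S(=O)(=O)c2ccc(C)cc2)C=C1[O-].[Li+].[Li+] | intermediate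
19 | lithium (R)-4-{2-[(3-methoxy-4-oxocyclohexa-2,5-dien-1-ylidene)methyl]-4,5-dimethoxybenzyl}-4,5-dihydrofuran-2-olate (p-quinone methide lactone enolate) | O1C[C@H](Cc2cc(OC)c(OC)cc2C=C2C=CC(=O)C(OC)=C2)C=C1[O-].[Li+] | intermediate
20 | (3aR,9R,9aS)-9-(4-hydroxy-3-methoxyphenyl)-6,7-dimethoxy-3a,4,9,9a-tetrahydronaphtho[2,3-c]furan-1(3H)-one | O1C[C@@H]2Cc3cc(OC)c(OC)cc3[C@@H](c3ccc(O)c(OC)c3)[C@@H]2C1=O | intermediate
21 | [(1R,2S,3R)-1-(4-hydroxy-3-methoxyphenyl)-6,7-dimethoxy-1,2,3,4-tetrahydronaphthalene-2,3-diyl]dimethanol | OC[C@@H]1Cc2cc(OC)c(OC)cc2[C@@H](c2ccc(O)c(OC)c2)[C@@H]1CO | intermediate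
22 | (1R,2S,3R)-1-(3,4-dimethoxyphenyl)-6,7-dimethoxy-2,3-bis(methoxymethyl)-1,2,3,4-tetrahydronaphthalene | COC[C@@H]1Cc2cc(OC)c(OC)cc2[C@@H](c2ccc(OC)c(OC)c2)[C@@H]1COC | target

**Step count**

Total step count: 10. Longest linear sequence: 9 steps (steps 1–4 and 6–10); step 5 is a one-step branch that feeds step 6.

**Steps most likely to fail**

1. Step 8 (Proposed new method). What may go wrong:
- loss of the quinone methide to intermolecular capture by phenoxide, amide or sulfinate, or to oligomerisation;
- quenching of the lactone enolate by proton transfer from the sulfonyl-bearing C–H;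
- Claisen-type self-condensation of the enolate on warming;
- poor facial discrimination at C1.

Fallback (known chemistry; cationic instead of anionic C1–C2 closure, no phenol needed): it sets out from aldehyde 11 and comes back at target 22. Commercial 3,4-dimethoxyphenylmagnesium bromide is added to 11 at −78 °C as in step 6 to give (4R)-4-{2-[(3,4-dimethoxyphenyl)(hydroxy)methyl]-4,5-dimethoxybenzyl}dihydrofuran-2(3H)-one F1. LiN(SiMe3)2 (2.2 equiv) and Me3SiCl in THF at −78 °C silylate both the alkoxide and the lactone enolate to give the silyl ketene acetal benzhydryl silyl ether F2. A catalytic amount of Me3SiOTf in CH2Cl2 at −78 °C ionises the benzhydryl silyl ether, and the diarylmethyl cation is captured at C2 by the ketene acetal. This is a Mukaiyama-type SN1 alkylation of a silyl ketene acetal by a benzhydryl electrophile, and it gives the O-methyl cis-lactone F3. The same half-chair preferences should govern C1, and DBU would equilibrate C2 if needed. LiAlH4 then gives the diol F4, and NaH/MeI (two methylations) gives 22.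

2. Step 7. What may go wrong: alkylation of the free guaiacol ring of a second molecule by the acid-generated benzhydryl cation (oligomerisation), or re-ionisation of the electron-rich sulfone during isolation.

Fallback (leaving group installed under basic conditions, phenol unmasked only inside the ring closure): it sets out from aldehyde 11 and comes back at 20. Phenol 12 is silylated with t-BuMe2SiCl/imidazole to (4-bromo-2-methoxyphenoxy)(tert-butyl)dimethylsilane F5 and converted with Mg into the aryl Grignard reagent F6. Addition to 11 at −78 °C, followed by t-BuCOCl/DMAP in the same flask, gives the benzhydryl pivalate silyl ether F7. LiN(SiMe3)2 (1.1 equiv) in THF at −78 °C forms the lactone lithium enolate F8. The anhydrous fluoride source (Me2N)3S+ Me3SiF2− then cleaves the aryl silyl ether, so that the phenoxide expels pivalate and generates 19 in the presence of the preformed enolate. 19 closes to 20 as in step 8.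

3. Step 6. What may go wrong: loss of chemoselectivity (attack on or enolisation of the lactone by the Grignard reagent), or sluggish magnesium insertion into the electron-rich aryl bromide.

Fallback (the diaryl carbon built by electrophilic acylation instead of a carbanion): it sets out from lactone 9 and comes back at the phenolic benzhydrol 16, which is then treated with p-TolSO2Na/HCl as in step 7. Vanillic acid is acetylated (Ac2O, pyridine) to 4-acetoxy-3-methoxybenzoic acid F9 and converted with (COCl)2/cat. DMF into 4-acetoxy-3-methoxybenzoyl chloride F10. Friedel–Crafts acylation of 9 (AlCl3, CH2Cl2, 0 °C) occurs para to the 3-methoxy group and gives the diaryl ketone aryl acetate F11. Luche reduction (NaBH4, CeCl3·7H2O, MeOH–THF, −20 °C) reduces the ketone, while the acetate still keeps it electrophilic, to the acetoxy carbinol F12. Brief K2CO3/MeOH at 0 °C then frees the phenol to give 16.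

**Further compounds**

F1 | step 8 | (4R)-4-{2-[(3,4-dimethoxyphenyl)(hydroxy)methyl]-4,5-dimethoxybenzyl}dihydrofuran-2(3H)-one | O1C[C@H](Cc2cc(OC)c(OC)cc2C(O)c2ccc(OC)c(OC)c2)CC1=O
F2 | step 8 | trimethylsilyl ketene acetal of the O-trimethylsilyl ether of F1 | O1C[C@H](Cc2cc(OC)c(OC)cc2C(O[Si](C)(C)C)c2ccc(OC)c(OC)c2)C=C1O[Si](C)(C)C
F3 | step 8 | (3aR,9R,9aS)-9-(3,4-dimethoxyphenyl)-6,7-dimethoxy-3a,4,9,9a-tetrahydronaphtho[2,3-c]furan-1(3H)-one | O1C[C@@H]2Cc3cc(OC)c(OC)cc3[C@@H](c3ccc(OC)c(OC)c3)[C@@H]2C1=O
F4 | step 8 | [(1R,2S,3R)-1-(3,4-dimethoxyphenyl)-6,7-dimethoxy-1,2,3,4-tetrahydronaphthalene-2,3-diyl]dimethanol | OC[C@@H]1Cc2cc(OC)c(OC)cc2[C@@H](c2ccc(OC)c(OC)c2)[C@@H]1CO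
F5 | step 7 | (4-bromo-2-methoxyphenoxy)(tert-butyl)dimethylsilane | COc1cc(Br)ccc1O[Si](C)(C)C(C)(C)C
F6 | step 7 | [4-(tert-butyldimethylsilyloxy)-3-methoxyphenyl]magnesium bromide | COc1cc([Mg]Br)ccc1O[Si](C)(C)C(C)(C)C
F7 | step 7 | [4-(tert-butyldimethylsilyloxy)-3-methoxyphenyl](4,5-dimethoxy-2-{[(3R)-5-oxotetrahydrofuran-3-yl]methyl}phenyl)methyl pivalate | O1C[C@H](Cc2cc(OC)c(OC)cc2C(OC(=O)C(C)(C)C)c2ccc(O[Si](C)(C)C(C)(C)C)c(OC)c2)CC1=O
F8 | step 7 | lithium lactone enolate of F7 | O1C[C@H](Cc2cc(OC)c(OC)cc2C(OC(=O)C(C)(C)C)c2ccc(O[Si](C)(C)C(C)(C)C)c(OC)c2)C=C1[O-].[Li+]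
F9 | step 6 | 4-acetoxy-3-methoxybenzoic acid | COc1cc(C(=O)O)ccc1OC(C)=O
F10 | step 6 | 4-acetoxy-3-methoxybenzoyl chloride | COc1cc(C(Cl)=O)ccc1OC(C)=O
F11 | step 6 | 4-(4,5-dimethoxy-2-{[(3R)-5-oxotetrahydrofuran-3-yl]methyl}benzoyl)-2-methoxyphenyl acetate | O1C[C@H](Cc2cc(OC)c(OC)cc2C(=O)c2ccc(OC(C)=O)c(OC)c2)CC1=O
F12 | step 6 | 4-[(4,5-dimethoxy-2-{[(3R)-5-oxotetrahydrofuran-3-yl]methyl}phenyl)(hydroxy)methyl]-2-methoxyphenyl acetate | O1C[C@H](Cc2cc(OC)c(OC)cc2C(O)c2ccc(OC(C)=O)c(OC)c2)CC1=O
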